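Readings and results stem from a simulated flask for substances that don't exist; scatter was added.

Late in both earlier runs, at 3.00 min, mono adduct reads 26 % in green and 25 % in ochre, level within the scatter, although ochre was charged with more reagent. Two of us read that differently.

the same everywhere: substrate 0.010 M (fed, over 3.0 min)
- green: reagent 0.010 M; run made earlier
- ochre: reagent 0.017 M; run made earlier
- midnight: reagent 0.0150 M; time 3.0 min
- autumn: reagent 0.0250 M; time 3.0 min

| run | time / min | mono adduct / % | tetra adduct / % |
|---|---|---|---|
| green | 0.417 | 0 | 0 |
| green | 0.833 | 6 | 2 |
| green | 1.33 | 10 | 0 |
| green | 1.50 | 11 | 0 |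
| green | 2.00 | 19 | 0 |
| green | 2.50 | 22 | 0 |
| green | 3.00 | 26 | 0 |
| ochre | 0.250 | 4 | 0 |
| ochre | 0.333 | 2 | 1 |
| ochre | 0.500 | 5 | 0 |
| ochre | 0.833 | 8 | 0 |
| ochre | 1.33 | 11 | 0 |
| ochre | 2.00 | 19 | 1 |
| ochre | 3.00 | 25 | 0 |

(standard deviation of a reading: 1.5 percentage points)

- a species is counted by the substrate in it: one side product counts as two
- reactions considered so far: substrate + reagent -> mono adduct + by-product; reagent + mono adduct -> bis adduct + by-product; substrate + bis adduct -> side product; reagent + bis adduct -> triple product + by-product; reagent + triple product -> tetra adduct + by-product
- percentages count the whole charge, also what has not yet gone in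

- which of these holds the largest part of the substrate at the end of midnight (bis adduct / mono adduct / substrate / tetra adduct / triple product)
- which of these holds the largest part of the substrate at the end of autumn (bis adduct / mono adduct / substrate / tetra adduct / triple product)
- amount of mono adduct at the end of autumn, in percent of the substrate charged

The maker of the forecast sees a split set by the feed, in which “about a quarter of what enters survives as mono”, and reads midnight and autumn as a hold after feeding. The forecast says bis adduct for midnight, bis adduct for autumn, and 20 % of mono adduct.

I see the flat top of a curve. Suppose substrate and mono adduct react with one common rate constant, and reagent stays at its charge (pseudo-first-order). Let x be rate constant times reagent times dosing time. Integrating feed in against loss out gives, as fractions of the charge at the end of the feed, substrate (1 − exp(−x))/x and mono adduct (1 − (1 + x)·exp(−x))/x.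

The mono curve tops near x = 2, at 29.7 %, so my mono figures run above the readings. I take green and ochre to stand on either side of that top, so I put x = 2 at the geometric mean of their reagent charges, which gives a rate constant of 51.1 /M/min. Then x is 2.30 for midnight and 3.83 for autumn, the feed number, the substrate lifetimes that fit into the feed.

Midnight then keeps 39.1 % as substrate, 29.1 % as mono adduct and 31.8 % beyond it, so I say substrate. Autumn keeps 25.5 % and 23.4 %, with 51.1 % beyond, so I say bis adduct.

Midnight ends with substrate on top at 41.2 %, against 30.2 % of bis adduct. Autumn, charged with more reagent than midnight, is where the forecast's view holds: bis adduct ends at 48.5 % and mono adduct at 18.1 %, nearer the forecast than my 23.4 %.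

    substrate + reagent → mono adduct + by-product (k = 78.0 /M/min)
    reagent + mono adduct → bis adduct + by-product (k = 95.0 /M/min)
    substrate + bis adduct → side product (k = 18.0 /M/min)
    reagent + bis adduct → triple product + by-product (k = 2.70 /M/min)
    reagent + triple product → tetra adduct + by-product (k = 76.0 /M/min)

In autumn at 1.50 min, substrate stood at 18.0 % while mono adduct was turning into bis adduct, which had reached 18.8 %. At 3.00 min, as the feed ended, substrate stood at 26.1 %, against 25.5 % from the feed number 3.83. In a neighbour of autumn charged with 0.043 M of reagent, the feed number becomes 6.60 and gives 15.1 % of substrate. That flask holds 14.3 % of substrate, with bis adduct on top at 63.6 %.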